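## Analysis of the target

Target 25 is an acyclic nine-carbon chain, numbered here C1 (the acetoxy-bearing olefinic carbon) to C9, that ends at C1′ of a 2,6,6-trimethylcyclohex-2-ene ring. C3 is a fully substituted carbon carrying an acetoxy group, a formyl group, the (E)-2-acetoxyvinyl unit C1=C2 and the chain methylene C4, and it is (R); C1′, an allylic CH held between the gem-dimethyl carbon C6′ and the ring olefin C2′=C3′, is (S). The two stereocentres are seven bonds apart (C3–C4–C5–C6=C7–C8–C9–C1′), so neither can direct the other and the C3 epimer would be expected to be almost inseparable; each centre therefore needs its own outside source of chirality, in high purity. Two olefin geometries must also be fixed, (E) at the trisubstituted C6=C7 and (E) at the enol acetate C1=C2. The sensitive groups are the enol acetate (cleaved by base and nucleophiles), the tertiary allylic acetate beside an aldehyde (ionisable by acid or low-valent metals and, in any hydroxy precursor, prone to acyl shift), and the 1,5-diene formed by C6=C7 and the ring olefin, which strong acid would cyclise. The hard part is C3, where one oxygen and three carbon arms at three oxidation levels must be assembled with absolute control and then elaborated without disturbing one another. The strategy rests on the substitution pattern of C3: an oxygen, a one-carbon oxygenated arm, a two-carbon sp2 arm and the chain carbon C4 are what remains when an oxygen nucleophile attacks the substituted allyl terminus generated from a 2-alkyl-2-vinyloxirane, the oxirane CH2O becoming the formyl carbon and the vinyl group becoming C1=C2.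

## Retrosynthetic reasoning

**25 back to 23.** The formyl group is taken back to primary alcohol 24 and this to silyl ether 23. No skeletal bond is cut; the point is order. An aldehyde at C3 would not survive the hydride and boron chemistry needed at C1=C2, so it is released last, from an alcohol whose α-carbon has no hydrogen and cannot epimerise. The forward steps must free and oxidise the hydroxyl without base, because in 24 a tertiary acetyl group sits next to a free primary hydroxyl.

**23 back to 21.** The tertiary acetate is cut at its acyl C–O bond to alcohol 22, which is traced to the 4-methoxybenzyl ether 21. The ether, not the ester, is carried through the metal-mediated steps, because a tertiary allylic acetate is a leaving group towards low-valent rhodium and palladium and an ether is not. The forward steps need an oxidative ether cleavage that spares an enol acetate and two trisubstituted olefins, and acylation of a hindered tertiary alcohol under non-ionising conditions.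

**21 back to 19.** The enol acetate is cut at the C1–O bond to the (E)-alkenylboronate 20, and the C1–B bond is cut back to the vinyl group of 19. The geometry is then decided by a β-hydride elimination that should give only the (E)-isomer, and the two vinyl carbons left by the key step become C1 and C2. Cross-metathesis is ruled out by the structure: the vinyl group and C6=C7 form a 1,6-diene that would ring-close to a cyclopentene and expel the terpenoid tail. The forward steps must borylate the vinyl C–H bond directly and exchange boron for acetate with retention.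

**19 back to 18.** Only the silyl group is removed. The primary hydroxyl of 18 is masked so that it neither binds boron and copper nor is acetylated together with the tertiary oxygen.

**18 back to 16 and 17 (key disconnection).** The C3–O bond is cut, giving the racemic-at-oxirane vinyl epoxide 16 and 4-methoxybenzyl alcohol 17. Cutting here, and not at a C–C bond of C3, uses the inherent pattern of C3 and lets a chiral palladium catalyst set the centre while both epimers of 16 are consumed. It also delivers the two oxygens differentiated, the tertiary one as an ether and the primary one free. The forward reaction must attack the substituted allyl terminus, not the CH2 terminus, and must equilibrate the allyl intermediates faster than it traps them.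

**16 back to 13 and 14.** The C2–C3 bond and the oxirane C–O bond are cut, giving α-chloro ketone 13 and vinylmagnesium bromide 14. No stereocontrol is wanted at this carbon, so plain carbonyl addition and halohydrin closure suffice. The forward step needs only 1,2-addition in preference to enolisation.

**13 back to 10 and 11.** The C3–C4 bond is cut between the carbonyl carbon and the chain, giving homoallylic bromide 10 (as Grignard reagent 12) and the chloroacetyl amide 11. This brings in C3 and the chloromethyl carbon at the right oxidation level in one step, without a separate homologation. The forward reaction must stop at the ketone, which the chelated adduct of an N-methoxy-N-methylamide ensures.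

**10 back to 6 and 7.** Bromide 10 comes from alcohol 9, in which the C5–C6 bond and the C7–CH3 bond are cut together, giving terminal alkyne 6 and oxirane 7. Syn addition of a methyl–aluminium bond across the alkyne fixes the (E) geometry of C6=C7 by mechanism, which a carbonyl olefination of a methyl ketone would not. The forward step must transfer the alkenyl group, not an alkyl group, from aluminium to the epoxide.

**6 back to 1.** Alkyne 6 is the dehydration-level equivalent of methyl ketone 4, which is the conjugate-reduction product of (S)-α-ionone 2, obtained from commercial racemic 1. No skeletal bond is made; C1′ is taken from the commodity enone by separating its enantiomers, because a CH flanked by a quaternary carbon and a trisubstituted olefin is not easy to address catalytically. The forward steps must reduce only the conjugated olefin and must never put C1′ at risk of deprotonation.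

## Alternatives that were turned down

**Alternative 1:** The ring is disconnected at the C1′–C6′ bond of ketone A1, 4-[(1S)-2,6,6-trimethylcyclohex-2-en-1-yl]butan-2-one (identical with 4), giving the achiral open-chain ketone A2, (5E)-6,10-dimethylundeca-5,9-dien-2-one. In the forward key step an engineered squalene–hopene cyclase protonates the terminal olefin of A2, the central olefin closes the six-membered ring onto the tertiary cation, and loss of a ring CH2 proton places the olefin in the 2-position.
- For: one catalytic step from a cheap achiral ketone, configuration from the active site, and no loss of half the material. On the ring stereocentre this is stronger than steps 1–2 here, and A1 could replace them without changing anything downstream.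
- Against: the cation can be quenched in other ways (trapping by the carbonyl oxygen, capture of water, loss of the other protons to the exocyclic or tetrasubstituted olefin), so the outcome depends on one enzyme variant and on whole-cell handling of a water-insoluble substrate. More important, it addresses only the easier stereocentre and leaves C3 to some other method.
- Comparison: the chosen strategy places its demanding step on C3 and accepts a separation of enantiomers for C1′; in place of the enzyme's economy it offers commercial reagents throughout.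

**Alternative 2:** The bond between C1′ and the first chain carbon is cut. In the forward key step the allylic alcohol A4, (1R)-2,4,4-trimethylcyclohex-2-en-1-ol, is heated under Johnson orthoester Claisen conditions; the ketene acetal rearranges [3,3] across the ring allyl unit and gives ester A3, ethyl 2-[(1S)-2,6,6-trimethylcyclohex-2-en-1-yl]acetate, with the olefin in its final position.
- For: transfer of chirality is dependable, because bond formation can only occur on the face that carried the oxygen, and A4 would come from catalytic asymmetric reduction of the enone. On enantiocontrol of C1′ this is at least as good as the chosen route.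
- Against: the new bond forms at a carbon attached to the gem-dimethyl carbon, so the rearrangement competes with elimination to a diene. A3 is also two carbons and an alkyne short of 6, so reduction, activation and acetylide displacement would be needed, about two steps more than 1 to 6 here. C3 is again untouched.
- Comparison: it is a longer way to the same intermediate and does not bear on the central problem.

**Alternative 3:** The C2–C3 bond is cut, C3 being made by adding an acetylide to the ketone of α-keto ester A6, ethyl (5E)-6-methyl-2-oxo-8-[(1S)-2,6,6-trimethylcyclohex-2-en-1-yl]oct-5-enoate. In the forward key step a zinc salt, an amine base and a chiral amino alcohol generate a zinc acetylide from a silyl-capped acetylene, which adds to one face of the chelated 1,2-dicarbonyl unit to give A5, ethyl (2R,5E)-2-hydroxy-6-methyl-2-[2-(trimethylsilyl)ethynyl]-8-[(1S)-2,6,6-trimethylcyclohex-2-en-1-yl]oct-5-enoate.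
- For: the stereocentre and a C–C bond are made together, the ester carbon is already the future formyl carbon, and A6 would be one step from Grignard reagent 12 and an oxalate. Above all, an alkyne gives the (E)-alkenylboronate by plain syn hydroboration, which is better precedented than the vinyl C–H borylation of step 10; on that point this alternative is stronger, and its step count would be about the same.
- Against: enantioselective alkynylation is far more secure for aldehydes than for ketones. Here an ester and a primary alkyl chain must be told apart through chelation alone, the ketone has an enolisable α-CH2 that invites self-condensation under amine and zinc, and silylacetylenes are among the less reactive partners. Any shortfall in selectivity at C3 is fatal, because the epimers cannot be removed.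
- Comparison: the chosen strategy offers a stereo-forming event whose known scope matches the substrate class, consumes both epimers of a racemic centre, and hands on the two C3 oxygens already differentiated.

Key step: step 8

Assumption on step 1: the levorotatory enantiomer of 1 is taken as the (S)-form, as α-ionone is commonly assigned, so fraction 2 is identified by the sign of its rotation.
Assumption on step 8: the (S,S)-ligand is taken to give the (R) ether, by analogy with the usual sense of this ligand family on diene monoepoxides; if the opposite sense is found, the (R,R)-ligand is used in the same way.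

## Route

Step 1
Reactants: 1 (±)-α-ionone, (3E)-4-(2,6,6-trimethylcyclohex-2-en-1-yl)but-3-en-2-one
Product: 2 (S)-α-ionone, (3E)-4-[(1S)-2,6,6-trimethylcyclohex-2-en-1-yl]but-3-en-2-one
Conditions: preparative supercritical-fluid chromatography, cellulose tris(3,5-dimethylphenylcarbamate) phase, CO2/i-PrOH, 35 °C; levorotatory fraction collected
Reagents that add atoms: none
Why: Chromatographic resolution on a chiral stationary phase; no bond is made or broken, and the enone chromophore allows UV-triggered collection. Under these neutral conditions the γ-hydrogen at C1′ is not removed, so the collected (S)-enantiomer should keep its configuration.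

Step 2
Reactants: 2 (S)-α-ionone
Product: 4 4-[(1S)-2,6,6-trimethylcyclohex-2-en-1-yl]butan-2-one, via triethylsilyl enol ether 3 (not isolated)
Conditions: Et3SiH, RhCl(PPh3)3 (cat.), neat, 50 °C; then K2CO3 (cat.), MeOH, rt
Reagents that add atoms: none
Why: Rhodium-catalysed 1,4-hydrosilylation of the enone with a monohydrosilane (conjugate reduction) should give silyl enol ether 3, and methanolysis releases the saturated ketone. The isolated trisubstituted ring olefin is not hydrosilylated and C1′ is not touched, so it stays (S).

Step 3
Reactants: 4 4-[(1S)-2,6,6-trimethylcyclohex-2-en-1-yl]butan-2-one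
Product: 6 (6S)-6-(but-3-yn-1-yl)-1,5,5-trimethylcyclohex-1-ene, via enol diethyl phosphate 5 (not isolated)
Conditions: LiN(i-Pr)2 (1.05 equiv), THF, −78 °C; ClP(O)(OEt)2, −78 °C → rt; LiN(i-Pr)2 (2.3 equiv), −78 °C → rt; H2O
Reagents that add atoms: none
Why: Kinetic deprotonation of the methyl ketone on its CH3 side, O-phosphorylation and base-induced β-elimination of the terminal enol phosphate (methyl ketone to terminal alkyne). The excess amide holds the product as its acetylide, which should prevent isomerisation to the allene.

Step 4
Reactants: 6 (6S)-6-(but-3-yn-1-yl)-1,5,5-trimethylcyclohex-1-ene; 7 oxirane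
Product: 9 (3E)-4-methyl-6-[(1S)-2,6,6-trimethylcyclohex-2-en-1-yl]hex-3-en-1-ol, via (E)-alkenyldimethylalane 8 (not isolated)
Conditions: Me3Al, Cp2ZrCl2 (0.25 equiv), CH2Cl2, 0 °C → rt; volatiles removed; n-BuLi, hexane, 0 °C; 7, THF, 0 °C → rt; H2O, aq. potassium sodium tartrate
Reagents that add atoms: trimethylaluminium, C[Al](C)C
Why: Zirconium-catalysed methylalumination of the terminal alkyne (Negishi carboalumination) adds CH3 and aluminium syn, with aluminium on the terminal carbon, so 8 is (E). Its lithium alanate should open oxirane with retention of the olefin geometry, which fixes the (E)-trisubstituted C6=C7.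

Step 5
Reactants: 9 (3E)-4-methyl-6-[(1S)-2,6,6-trimethylcyclohex-2-en-1-yl]hex-3-en-1-ol
Product: 10 (6S)-6-[(3E)-6-bromo-3-methylhex-3-en-1-yl]-1,5,5-trimethylcyclohex-1-ene
Conditions: CBr4, PPh3, CH2Cl2, 0 °C
Reagents that add atoms: carbon tetrabromide, BrC(Br)(Br)Br
Why: Appel bromination, an SN2 displacement at the primary carbon via the alkoxyphosphonium salt, under neutral conditions that spare the acid-sensitive 1,5-diene.

Step 6
Reactants: 10 (6S)-6-[(3E)-6-bromo-3-methylhex-3-en-1-yl]-1,5,5-trimethylcyclohex-1-ene; 11 2-chloro-N-methoxy-N-methylacetamide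
Product: 13 (5E)-1-chloro-6-methyl-8-[(1S)-2,6,6-trimethylcyclohex-2-en-1-yl]oct-5-en-2-one, via Grignard reagent 12 (not isolated)
Conditions: Mg, THF, rt → 45 °C; then 11, THF, −20 → 0 °C; 1 M HCl
Reagents that add atoms: none
Why: Grignard formation from the primary homoallylic bromide and acylation by the N-methoxy-N-methylamide (Weinreb ketone synthesis). The magnesium-chelated tetrahedral adduct should persist until the acidic quench, so no second addition occurs and the α-chlorine is kept.

Step 7
Reactants: 13 (5E)-1-chloro-6-methyl-8-[(1S)-2,6,6-trimethylcyclohex-2-en-1-yl]oct-5-en-2-one; 14 vinylmagnesium bromide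
Product: 16 2-ethenyl-2-{(3E)-4-methyl-6-[(1S)-2,6,6-trimethylcyclohex-2-en-1-yl]hex-3-en-1-yl}oxirane (both epimers at the oxirane carbon), via chlorohydrin magnesium alkoxide 15 (not isolated)
Conditions: 14 (1.2 equiv), THF, −78 °C; then 3 M NaOH, 0 °C → rt
Reagents that add atoms: none
Why: 1,2-Addition of the vinyl Grignard reagent to the α-chloro ketone, then intramolecular SN2 closure of the chlorohydrin alkoxide once hydroxide is added (halohydrin route to 2-alkyl-2-vinyloxiranes). The carbinol carbon is formed without control, which is intended, since the next step is stereoconvergent.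

Step 8
Reactants: 16 2-ethenyl-2-{(3E)-4-methyl-6-[(1S)-2,6,6-trimethylcyclohex-2-en-1-yl]hex-3-en-1-yl}oxirane (both epimers); 17 4-methoxybenzyl alcohol
Product: 18 (2R,5E)-2-ethenyl-2-[(4-methoxyphenyl)methoxy]-6-methyl-8-[(1S)-2,6,6-trimethylcyclohex-2-en-1-yl]oct-5-en-1-ol
Conditions: 17 (1.1 equiv), Pd2(dba)3·CHCl3 (1 mol%), N,N'-[(1S,2S)-cyclohexane-1,2-diyl]bis[2-(diphenylphosphanyl)benzamide] (3 mol%), BEt3 (1–2 mol%), CH2Cl2, rt
Reagents that add atoms: none
Why: Zerovalent palladium carrying the chiral bisphosphine coordinates the vinyl group of either epimer of 16 and ionises the allylic C–O bond with relief of ring strain, giving a zwitterionic η3-allyl palladium alkoxide whose substituted terminus bears the chain and the CH2O– arm. The two diastereomeric allyl complexes exchange palladium between the faces through the η1 form at the unsubstituted CH2 terminus, and this exchange should outrun capture, so both epimers funnel into one product (dynamic kinetic asymmetric transformation). BEt3 binds the alkoxide and, with 17, forms a borate that passes the 4-methoxybenzyloxy group to the adjacent substituted terminus, which is why the C–O bond is made at the fully substituted carbon and not at the CH2 terminus. The closest known reaction type is the palladium-catalysed asymmetric addition of alcohols to 2-alkyl-2-vinyloxiranes with a trialkylborane co-catalyst, which covers long alkyl groups on the oxirane carbon. No ring is closed; one C–O bond and one stereocentre are formed. The (R) configuration is set by the chiral pocket of the ligand acting on the equilibrating allyl complexes, independently of the ring centre seven bonds away. The step needs branched-over-linear regioselectivity, secured by the boron tether to the neighbouring alkoxide, and chemoselectivity for the vinyloxirane, secured because the two trisubstituted olefins carry no allylic leaving group and do not ionise at zerovalent palladium.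

Step 9
Reactants: 18 (2R,5E)-2-ethenyl-2-[(4-methoxyphenyl)methoxy]-6-methyl-8-[(1S)-2,6,6-trimethylcyclohex-2-en-1-yl]oct-5-en-1-ol
Product: 19 tert-butyl({(2R,5E)-2-ethenyl-2-[(4-methoxyphenyl)methoxy]-6-methyl-8-[(1S)-2,6,6-trimethylcyclohex-2-en-1-yl]oct-5-en-1-yl}oxy)dimethylsilane
Conditions: TBSCl, imidazole, DMF, rt
Reagents that add atoms: tert-butyldimethylsilyl chloride, CC(C)(C)[Si](C)(C)Cl
Why: Imidazole-mediated silylation of the only hydroxyl group present; the silyl ether should survive the rhodium, copper, quinone and acylation steps that follow.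

Step 10
Reactants: 19 tert-butyl({(2R,5E)-2-ethenyl-2-[(4-methoxyphenyl)methoxy]-6-methyl-8-[(1S)-2,6,6-trimethylcyclohex-2-en-1-yl]oct-5-en-1-yl}oxy)dimethylsilane
Product: 20 2-[(1E,3R,6E)-3-({[tert-butyl(dimethyl)silyl]oxy}methyl)-3-[(4-methoxyphenyl)methoxy]-7-methyl-9-[(1S)-2,6,6-trimethylcyclohex-2-en-1-yl]nona-1,6-dien-1-yl]-4,4,5,5-tetramethyl-1,3,2-dioxaborolane
Conditions: HBpin, norbornene, [Rh(cod)2]BF4 (cat.), [2-(4-isopropyl-4,5-dihydro-1,3-oxazol-2-yl)ferrocenyl]diphenylphosphane (iPr-Foxap, cat.), THF, rt
Reagents that add atoms: pinacolborane, CC1(C)OBOC1(C)C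
Why: Rhodium-catalysed dehydrogenative borylation of a terminal alkene: insertion of the vinyl group into the Rh–B bond with boron on the terminal carbon, then β-hydride elimination, should give the (E)-alkenylboronate, with norbornene taking up the hydrogen. The vinyl group has no allylic hydrogen, so no allylboronate can form, and the two trisubstituted olefins are too hindered to insert.

Step 11
Reactants: 20 2-[(1E,3R,6E)-3-({[tert-butyl(dimethyl)silyl]oxy}methyl)-3-[(4-methoxyphenyl)methoxy]-7-methyl-9-[(1S)-2,6,6-trimethylcyclohex-2-en-1-yl]nona-1,6-dien-1-yl]-4,4,5,5-tetramethyl-1,3,2-dioxaborolane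
Product: 21 (1E,3R,6E)-3-({[tert-butyl(dimethyl)silyl]oxy}methyl)-3-[(4-methoxyphenyl)methoxy]-7-methyl-9-[(1S)-2,6,6-trimethylcyclohex-2-en-1-yl]nona-1,6-dien-1-yl acetate
Conditions: Cu(OAc)2 (2.5 equiv), Et3N, 4 Å MS, MeCN, air, rt → 40 °C
Reagents that add atoms: copper diacetate Cu(OAc)2, CC(=O)[O-].CC(=O)[O-].[Cu+2]
Why: Copper-mediated oxidative C–O coupling of an alkenylboronate with a carboxylate (Chan–Lam-type acetoxylation): transmetalation to copper, oxidation to trivalent copper and reductive elimination of the alkenyl acetate proceed with retention, so the (E)-boronate should give the (E)-enol acetate.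

Step 12
Reactants: 21 (1E,3R,6E)-3-({[tert-butyl(dimethyl)silyl]oxy}methyl)-3-[(4-methoxyphenyl)methoxy]-7-methyl-9-[(1S)-2,6,6-trimethylcyclohex-2-en-1-yl]nona-1,6-dien-1-yl acetate
Product: 22 (1E,3R,6E)-3-({[tert-butyl(dimethyl)silyl]oxy}methyl)-3-hydroxy-7-methyl-9-[(1S)-2,6,6-trimethylcyclohex-2-en-1-yl]nona-1,6-dien-1-yl acetate
Conditions: DDQ, CH2Cl2/pH 7 buffer, 0 °C
Reagents that add atoms: none
Why: Oxidative cleavage of the 4-methoxybenzyl ether by DDQ (hydride abstraction to the benzylic oxocarbenium ion, then hydrolysis). Buffered neutral conditions at low temperature should spare the enol acetate, the silyl ether and the olefins.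

Step 13
Reactants: 22 (1E,3R,6E)-3-({[tert-butyl(dimethyl)silyl]oxy}methyl)-3-hydroxy-7-methyl-9-[(1S)-2,6,6-trimethylcyclohex-2-en-1-yl]nona-1,6-dien-1-yl acetate
Product: 23 (1E,3R,6E)-3-(acetyloxy)-3-({[tert-butyl(dimethyl)silyl]oxy}methyl)-7-methyl-9-[(1S)-2,6,6-trimethylcyclohex-2-en-1-yl]nona-1,6-dien-1-yl acetate
Conditions: Ac2O, DMAP, Et3N, CH2Cl2, rt → 35 °C
Reagents that add atoms: acetic anhydride, CC(=O)OC(C)=O
Why: DMAP-catalysed acylation of a tertiary alcohol through the N-acetylpyridinium ion (Steglich-type). Basic, non-ionising conditions avoid allylic transposition, and the C–O bond at C3 is not broken, so the configuration is kept.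

Step 14
Reactants: 23 (1E,3R,6E)-3-(acetyloxy)-3-({[tert-butyl(dimethyl)silyl]oxy}methyl)-7-methyl-9-[(1S)-2,6,6-trimethylcyclohex-2-en-1-yl]nona-1,6-dien-1-yl acetate
Product: 24 (1E,3R,6E)-3-(acetyloxy)-3-(hydroxymethyl)-7-methyl-9-[(1S)-2,6,6-trimethylcyclohex-2-en-1-yl]nona-1,6-dien-1-yl acetate
Conditions: HF·pyridine, pyridine, THF, 0 °C
Reagents that add atoms: none
Why: Fluoride-mediated desilylation under buffered, weakly acidic conditions. Base is avoided because it would cleave the enol acetate and move the tertiary acetyl group onto the primary hydroxyl.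

Step 15
Reactants: 24 (1E,3R,6E)-3-(acetyloxy)-3-(hydroxymethyl)-7-methyl-9-[(1S)-2,6,6-trimethylcyclohex-2-en-1-yl]nona-1,6-dien-1-yl acetate
Product: 25 (1E,3R,6E)-3-(acetyloxy)-3-formyl-7-methyl-9-[(1S)-2,6,6-trimethylcyclohex-2-en-1-yl]nona-1,6-dien-1-yl acetate
Conditions: Dess–Martin periodinane, NaHCO3, CH2Cl2, 0 °C → rt
Reagents that add atoms: none
Why: Dess–Martin oxidation of the primary alcohol to the aldehyde under buffered neutral conditions. The α-carbon is fully substituted, so no enolisation, epimerisation or acyl migration is possible once the aldehyde is formed.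

## Compound list

1 | (±)-α-ionone, (3E)-4-(2,6,6-trimethylcyclohex-2-en-1-yl)but-3-en-2-one (racemic) | CC(=O)/C=C/C1C(C)=CCCC1(C)C | starting material
2 | (S)-α-ionone, (3E)-4-[(1S)-2,6,6-trimethylcyclohex-2-en-1-yl]but-3-en-2-one | CC(=O)/C=C/[C@@H]1C(C)=CCCC1(C)C | intermediate
3 | triethyl({4-[(1S)-2,6,6-trimethylcyclohex-2-en-1-yl]but-2-en-2-yl}oxy)silane (E/Z mixture) | CC[Si](CC)(CC)OC(C)=CC[C@@H]1C(C)=CCCC1(C)C | intermediate (not isolated)
4 | 4-[(1S)-2,6,6-trimethylcyclohex-2-en-1-yl]butan-2-one | CC(=O)CC[C@@H]1C(C)=CCCC1(C)C | intermediate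
5 | diethyl 4-[(1S)-2,6,6-trimethylcyclohex-2-en-1-yl]but-1-en-2-yl phosphate | C=C(CC[C@@H]1C(C)=CCCC1(C)C)OP(=O)(OCC)OCC | intermediate (not isolated)
6 | (6S)-6-(but-3-yn-1-yl)-1,5,5-trimethylcyclohex-1-ene | C#CCC[C@@H]1C(C)=CCCC1(C)C | intermediate
7 | oxirane | C1CO1 | starting material
8 | dimethyl{(1E)-2-methyl-4-[(1S)-2,6,6-trimethylcyclohex-2-en-1-yl]but-1-en-1-yl}alumane | C[Al](C)/C=C(\C)CC[C@@H]1C(C)=CCCC1(C)C | intermediate (not isolated)
9 | (3E)-4-methyl-6-[(1S)-2,6,6-trimethylcyclohex-2-en-1-yl]hex-3-en-1-ol | OCC/C=C(\C)CC[C@@H]1C(C)=CCCC1(C)C | intermediate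
10 | (6S)-6-[(3E)-6-bromo-3-methylhex-3-en-1-yl]-1,5,5-trimethylcyclohex-1-ene | BrCC/C=C(\C)CC[C@@H]1C(C)=CCCC1(C)C | intermediate
11 | 2-chloro-N-methoxy-N-methylacetamide | ClCC(=O)N(C)OC | starting material
12 | bromo{(3E)-4-methyl-6-[(1S)-2,6,6-trimethylcyclohex-2-en-1-yl]hex-3-en-1-yl}magnesium | Br[Mg]CC/C=C(\C)CC[C@@H]1C(C)=CCCC1(C)C | intermediate (not isolated)
13 | (5E)-1-chloro-6-methyl-8-[(1S)-2,6,6-trimethylcyclohex-2-en-1-yl]oct-5-en-2-one | ClCC(=O)CC/C=C(\C)CC[C@@H]1C(C)=CCCC1(C)C | intermediate
14 | vinylmagnesium bromide | C=C[Mg]Br | starting material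
15 | bromomagnesium alkoxide of (6E)-3-(chloromethyl)-7-methyl-9-[(1S)-2,6,6-trimethylcyclohex-2-en-1-yl]nona-1,6-dien-3-ol (both epimers at C3) | C=CC(CCl)(CC/C=C(\C)CC[C@@H]1C(C)=CCCC1(C)C)O[Mg]Br | intermediate (not isolated)
16 | 2-ethenyl-2-{(3E)-4-methyl-6-[(1S)-2,6,6-trimethylcyclohex-2-en-1-yl]hex-3-en-1-yl}oxirane (both epimers at the oxirane carbon) | C=CC1(CO1)CC/C=C(\C)CC[C@@H]1C(C)=CCCC1(C)C | intermediate
17 | 4-methoxybenzyl alcohol | COc1ccc(CO)cc1 | starting material
18 | (2R,5E)-2-ethenyl-2-[(4-methoxyphenyl)methoxy]-6-methyl-8-[(1S)-2,6,6-trimethylcyclohex-2-en-1-yl]oct-5-en-1-ol | C=C[C@@](CO)(CC/C=C(\C)CC[C@@H]1C(C)=CCCC1(C)C)OCc1ccc(OC)cc1 | intermediate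
19 | tert-butyl({(2R,5E)-2-ethenyl-2-[(4-methoxyphenyl)methoxy]-6-methyl-8-[(1S)-2,6,6-trimethylcyclohex-2-en-1-yl]oct-5-en-1-yl}oxy)dimethylsilane | C=C[C@@](CO[Si](C)(C)C(C)(C)C)(CC/C=C(\C)CC[C@@H]1C(C)=CCCC1(C)C)OCc1ccc(OC)cc1 | intermediate
20 | 2-[(1E,3R,6E)-3-({[tert-butyl(dimethyl)silyl]oxy}methyl)-3-[(4-methoxyphenyl)methoxy]-7-methyl-9-[(1S)-2,6,6-trimethylcyclohex-2-en-1-yl]nona-1,6-dien-1-yl]-4,4,5,5-tetramethyl-1,3,2-dioxaborolane | CC1(C)OB(/C=C/[C@@](CO[Si](C)(C)C(C)(C)C)(CC/C=C(\C)CC[C@@H]2C(C)=CCCC2(C)C)OCc2ccc(OC)cc2)OC1(C)C | intermediate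
21 | (1E,3R,6E)-3-({[tert-butyl(dimethyl)silyl]oxy}methyl)-3-[(4-methoxyphenyl)methoxy]-7-methyl-9-[(1S)-2,6,6-trimethylcyclohex-2-en-1-yl]nona-1,6-dien-1-yl acetate | CC(=O)O/C=C/[C@@](CO[Si](C)(C)C(C)(C)C)(CC/C=C(\C)CC[C@@H]1C(C)=CCCC1(C)C)OCc1ccc(OC)cc1 | intermediate
22 | (1E,3R,6E)-3-({[tert-butyl(dimethyl)silyl]oxy}methyl)-3-hydroxy-7-methyl-9-[(1S)-2,6,6-trimethylcyclohex-2-en-1-yl]nona-1,6-dien-1-yl acetate | CC(=O)O/C=C/[C@@](CO[Si](C)(C)C(C)(C)C)(CC/C=C(\C)CC[C@@H]1C(C)=CCCC1(C)C)O | intermediate
23 | (1E,3R,6E)-3-(acetyloxy)-3-({[tert-butyl(dimethyl)silyl]oxy}methyl)-7-methyl-9-[(1S)-2,6,6-trimethylcyclohex-2-en-1-yl]nona-1,6-dien-1-yl acetate | CC(=O)O/C=C/[C@@](CO[Si](C)(C)C(C)(C)C)(CC/C=C(\C)CC[C@@H]1C(C)=CCCC1(C)C)OC(C)=O | intermediate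
24 | (1E,3R,6E)-3-(acetyloxy)-3-(hydroxymethyl)-7-methyl-9-[(1S)-2,6,6-trimethylcyclohex-2-en-1-yl]nona-1,6-dien-1-yl acetate | CC(=O)O/C=C/[C@@](CO)(CC/C=C(\C)CC[C@@H]1C(C)=CCCC1(C)C)OC(C)=O | intermediate
25 | (1E,3R,6E)-3-(acetyloxy)-3-formyl-7-methyl-9-[(1S)-2,6,6-trimethylcyclohex-2-en-1-yl]nona-1,6-dien-1-yl acetate | CC(=O)O/C=C/[C@@](C=O)(CC/C=C(\C)CC[C@@H]1C(C)=CCCC1(C)C)OC(C)=O | target

## Step count and least certain steps

Total step count: 15. Longest linear sequence: 15 steps (1 to 25; the route is linear, and 7, 11, 14 and 17 are used as purchased).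

**Step 8 (key step).** The most likely failure is incomplete face exchange of the allyl complexes before capture, that is, loss of stereoconvergence. This would leave the C2 epimer as an admixture that cannot be removed, because the two stereocentres are too far apart for the epimers to differ. Attack at the unsubstituted terminus is a lesser risk. The fallback sets out from 10 and returns at 19, and sets the centre by reagent-controlled epoxidation instead. Grignard reagent 12, made from 10, is added across propargyl alcohol with CuI catalysis and protonated to give (5E)-6-methyl-2-methylidene-8-[(1S)-2,6,6-trimethylcyclohex-2-en-1-yl]oct-5-en-1-ol F1. Sharpless asymmetric epoxidation (Ti(Oi-Pr)4, L-(+)-diisopropyl tartrate, t-BuOOH, 4 Å MS, −20 °C), which acts only on the allylic alcohol olefin, should give [(2S)-2-{(3E)-4-methyl-6-[(1S)-2,6,6-trimethylcyclohex-2-en-1-yl]hex-3-en-1-yl}oxiran-2-yl]methanol F2. TBSCl and imidazole give tert-butyl({(2R)-2-[(3E)-4-methyl-6-[(1S)-2,6,6-trimethylcyclohex-2-en-1-yl]hex-3-en-1-yl]oxiran-2-yl}methoxy)dimethylsilane F3. Excess dimethylsulfonium methylide opens the oxirane at its CH2 and eliminates to the one-carbon-homologated tertiary allylic alcohol (3R,6E)-3-({[tert-butyl(dimethyl)silyl]oxy}methyl)-7-methyl-9-[(1S)-2,6,6-trimethylcyclohex-2-en-1-yl]nona-1,6-dien-3-ol F4. 4-Methoxybenzyl transfer under neutral conditions from 2-(4-methoxybenzyloxy)-4-methylquinoline and methyl triflate then returns to 19.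

**Step 10.** Hydroboration of the vinyl group may compete, or β-elimination of the allylic oxygen from the alkylrhodium intermediate may take the place of β-hydride elimination; insertion may also be slow because the vinyl group sits on a fully substituted carbon. The fallback runs from 19 to 21 without boron at C1. Hydroboration with 9-BBN and oxidation with NaBO3·4H2O give (3R,6E)-3-({[tert-butyl(dimethyl)silyl]oxy}methyl)-3-[(4-methoxyphenyl)methoxy]-7-methyl-9-[(1S)-2,6,6-trimethylcyclohex-2-en-1-yl]non-6-en-1-ol F5. Dess–Martin oxidation gives (3R,6E)-3-({[tert-butyl(dimethyl)silyl]oxy}methyl)-3-[(4-methoxyphenyl)methoxy]-7-methyl-9-[(1S)-2,6,6-trimethylcyclohex-2-en-1-yl]non-6-enal F6. Enol acetylation (Ac2O, Et3N, DMAP, rt) then gives 21. The (E)-isomer is expected to prevail because the (Z)-isomer places the fully substituted carbon cis to the acetoxy group, and the minor isomer would be removed by chromatography. The temperature is kept low to limit β-elimination of the ether oxygen from the enolate.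

**Step 11.** Boron-to-copper transfer from the hindered pinacol ester may be slow, so that protodeboronation and oxidative dimerisation overtake C–O coupling. The fallback runs from 20 to 21 and takes boron out of the coupling, so that the alkenyl carbon enters the copper cycle as a halide and no transmetalation is needed. Iododeboronation (aq. NaOH, then I2, one equivalent, THF, 0 °C) proceeds through the hydroxyboronate complex with retention of geometry. That complex is far more nucleophilic than the trisubstituted olefins, so the step should give tert-butyl{[(2R,5E)-2-[(E)-2-iodoethenyl]-2-[(4-methoxyphenyl)methoxy]-6-methyl-8-[(1S)-2,6,6-trimethylcyclohex-2-en-1-yl]oct-5-en-1-yl]oxy}dimethylsilane F7. Copper-catalysed O-vinylation of acetate (CuI, N,N′-dimethylethane-1,2-diamine, CsOAc, toluene, 80 °C) then gives 21. This is an Ullmann-type substitution at the alkenyl carbon of the kind used to make enol esters and enol lactones from alkenyl halides, and it keeps the olefin geometry.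

**Step 14.** The tertiary acetyl group may migrate onto the freshly freed primary hydroxyl, and the enol acetate may be partly cleaved. The fallback runs from 22 to 25 and moves the tertiary acetylation to the end, so that no hydroxy acetate is ever formed. HF·pyridine gives (1E,3R,6E)-3-hydroxy-3-(hydroxymethyl)-7-methyl-9-[(1S)-2,6,6-trimethylcyclohex-2-en-1-yl]nona-1,6-dien-1-yl acetate F8. Parikh–Doering oxidation (SO3·pyridine, DMSO, i-Pr2NEt), which cannot touch the tertiary hydroxyl and does not cleave the diol, gives (1E,3R,6E)-3-formyl-3-hydroxy-7-methyl-9-[(1S)-2,6,6-trimethylcyclohex-2-en-1-yl]nona-1,6-dien-1-yl acetate F9. Ac2O, DMAP and Et3N then acetylate the tertiary hydroxyl to 25.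

**Step 7.** The basic Grignard reagent may enolise the chloro ketone instead of adding to the carbonyl, and the acid-sensitive vinyloxirane may be lost on purification. The fallback runs from 10 to 16 through the enone. Grignard reagent 12 is added to acrolein and the adduct is quenched with aq. NH4Cl to give (6E)-7-methyl-9-[(1S)-2,6,6-trimethylcyclohex-2-en-1-yl]nona-1,6-dien-3-ol F10. Dess–Martin oxidation gives (6E)-7-methyl-9-[(1S)-2,6,6-trimethylcyclohex-2-en-1-yl]nona-1,6-dien-3-one F11. Corey–Chaykovsky epoxidation with dimethylsulfonium methylide (Me3S+ I−, KN(SiMe3)2, THF, −10 °C), which adds to the carbonyl group of enones, returns to 16.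

## Further compounds

F1 | step 8 | (5E)-6-methyl-2-methylidene-8-[(1S)-2,6,6-trimethylcyclohex-2-en-1-yl]oct-5-en-1-ol | C=C(CO)CC/C=C(\C)CC[C@@H]1C(C)=CCCC1(C)C
F2 | step 8 | [(2S)-2-{(3E)-4-methyl-6-[(1S)-2,6,6-trimethylcyclohex-2-en-1-yl]hex-3-en-1-yl}oxiran-2-yl]methanol | OC[C@@]1(CC/C=C(\C)CC[C@@H]2C(C)=CCCC2(C)C)CO1
F3 | step 8 | tert-butyl({(2R)-2-[(3E)-4-methyl-6-[(1S)-2,6,6-trimethylcyclohex-2-en-1-yl]hex-3-en-1-yl]oxiran-2-yl}methoxy)dimethylsilane | CC(C)(C)[Si](C)(C)OC[C@@]1(CC/C=C(\C)CC[C@@H]2C(C)=CCCC2(C)C)CO1
F4 | step 8 | (3R,6E)-3-({[tert-butyl(dimethyl)silyl]oxy}methyl)-7-methyl-9-[(1S)-2,6,6-trimethylcyclohex-2-en-1-yl]nona-1,6-dien-3-ol | C=C[C@@](CO[Si](C)(C)C(C)(C)C)(CC/C=C(\C)CC[C@@H]1C(C)=CCCC1(C)C)O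
F5 | step 10 | (3R,6E)-3-({[tert-butyl(dimethyl)silyl]oxy}methyl)-3-[(4-methoxyphenyl)methoxy]-7-methyl-9-[(1S)-2,6,6-trimethylcyclohex-2-en-1-yl]non-6-en-1-ol | OCC[C@@](CO[Si](C)(C)C(C)(C)C)(CC/C=C(\C)CC[C@@H]1C(C)=CCCC1(C)C)OCc1ccc(OC)cc1
F6 | step 10 | (3R,6E)-3-({[tert-butyl(dimethyl)silyl]oxy}methyl)-3-[(4-methoxyphenyl)methoxy]-7-methyl-9-[(1S)-2,6,6-trimethylcyclohex-2-en-1-yl]non-6-enal | O=CC[C@@](CO[Si](C)(C)C(C)(C)C)(CC/C=C(\C)CC[C@@H]1C(C)=CCCC1(C)C)OCc1ccc(OC)cc1
F7 | step 11 | tert-butyl{[(2R,5E)-2-[(E)-2-iodoethenyl]-2-[(4-methoxyphenyl)methoxy]-6-methyl-8-[(1S)-2,6,6-trimethylcyclohex-2-en-1-yl]oct-5-en-1-yl]oxy}dimethylsilane | I/C=C/[C@@](CO[Si](C)(C)C(C)(C)C)(CC/C=C(\C)CC[C@@H]1C(C)=CCCC1(C)C)OCc1ccc(OC)cc1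
F8 | step 14 | (1E,3R,6E)-3-hydroxy-3-(hydroxymethyl)-7-methyl-9-[(1S)-2,6,6-trimethylcyclohex-2-en-1-yl]nona-1,6-dien-1-yl acetate | CC(=O)O/C=C/[C@@](CO)(CC/C=C(\C)CC[C@@H]1C(C)=CCCC1(C)C)O
F9 | step 14 | (1E,3R,6E)-3-formyl-3-hydroxy-7-methyl-9-[(1S)-2,6,6-trimethylcyclohex-2-en-1-yl]nona-1,6-dien-1-yl acetate | CC(=O)O/C=C/[C@@](C=O)(CC/C=C(\C)CC[C@@H]1C(C)=CCCC1(C)C)O
F10 | step 7 | (6E)-7-methyl-9-[(1S)-2,6,6-trimethylcyclohex-2-en-1-yl]nona-1,6-dien-3-ol (both epimers at C3) | C=CC(O)CC/C=C(\C)CC[C@@H]1C(C)=CCCC1(C)C
F11 | step 7 | (6E)-7-methyl-9-[(1S)-2,6,6-trimethylcyclohex-2-en-1-yl]nona-1,6-dien-3-one | C=CC(=O)CC/C=C(\C)CC[C@@H]1C(C)=CCCC1(C)C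
A1 | alternative 1 | 4-[(1S)-2,6,6-trimethylcyclohex-2-en-1-yl]butan-2-one | CC(=O)CC[C@@H]1C(C)=CCCC1(C)C
A2 | alternative 1 | (5E)-6,10-dimethylundeca-5,9-dien-2-one | CC(=O)CC/C=C(\C)CCC=C(C)C
A3 | alternative 2 | ethyl 2-[(1S)-2,6,6-trimethylcyclohex-2-en-1-yl]acetate | CCOC(=O)C[C@@H]1C(C)=CCCC1(C)C
A4 | alternative 2 | (1R)-2,4,4-trimethylcyclohex-2-en-1-ol | O[C@@H]1CCC(C)(C)C=C1C
A5 | alternative 3 | ethyl (2R,5E)-2-hydroxy-6-methyl-2-[2-(trimethylsilyl)ethynyl]-8-[(1S)-2,6,6-trimethylcyclohex-2-en-1-yl]oct-5-enoate | C[Si](C)(C)C#C[C@@](C(=O)OCC)(CC/C=C(\C)CC[C@@H]1C(C)=CCCC1(C)C)O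
A6 | alternative 3 | ethyl (5E)-6-methyl-2-oxo-8-[(1S)-2,6,6-trimethylcyclohex-2-en-1-yl]oct-5-enoate | CCOC(=O)C(=O)CC/C=C(\C)CC[C@@H]1C(C)=CCCC1(C)C
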